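**Strategy.** The trimer is cut at the C4–C6 interflavan bond into a bromine-capped epicatechin-(4β→8)-epicatechin C4 electrophile, made from (−)-epicatechin, and an 8-bromo terminal unit built de novo. The key step exploits ring C of that terminal unit: O1–C8a is an aryl ether on a ring A that can be carried as a fluoroarene, and C2–C3 joins two oxygen-bearing stereocentres in a 2,3-cis array. A zinc-catalysed asymmetric syn-aldol between an α-hydroxy 2,4,6-trifluorophenyl ketone and 3,4-bis(benzyloxy)benzaldehyde forms C2–C3 and both stereocentres; the aldolate oxygen then closes ring C by SNAr at C8a in the same flask. The remaining fluorines are later exchanged for benzyloxy groups.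

Key step: step 2

Remark: the (S,S)-ligand is assumed to deliver the (2S,3R)-syn adduct 7 (its antipode is taken if a model aldol shows the opposite sense); C4 of diols 9–11 is an epimer mixture written without descriptor because it becomes CH2 in step 5.

**Step 1**
Reactants: 1 1,3,5-trifluorobenzene; 2 2-[(tert-butyldimethylsilyl)oxy]-N-methoxy-N-methylacetamide
Product: 5 2-hydroxy-1-(2,4,6-trifluorophenyl)ethan-1-one, via 2,4,6-trifluorophenyllithium 3 (not isolated), via silyl ether ketone 4 (not isolated)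
Conditions: n-BuLi, THF, −78 °C; then 2, −78 → −40 °C; then HCl, MeOH, rt
Reagents that add atoms: none
Why: Lithiation between two fluorines gives the aryllithium, which acylates once on the N-methoxy-N-methylamide (Weinreb ketone synthesis) because the chelated tetrahedral adduct survives until the acidic quench, which also cleaves the silyl ether.

**Step 2**
Reactants: 5 2-hydroxy-1-(2,4,6-trifluorophenyl)ethan-1-one; 6 3,4-bis(benzyloxy)benzaldehyde
Product: 9 (2R,3R)-2-[3,4-bis(benzyloxy)phenyl]-5,7-difluorochromane-3,4-diol (C4 epimers), via syn-aldol adduct 7 (not isolated), via cis-3-hydroxyflavan-4-one 8 (not isolated)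
Conditions: (S,S)-ProPhenol (10 mol %), Et2Zn (20 mol %), 4 Å molecular sieves, THF, −30 °C; then DBU, −20 → 0 °C; then NaBH4, MeOH, −20 °C
Reagents that add atoms: none
Why: Proposed new method: the complex formed from Et2Zn and (S,S)-ProPhenol turns 5 into a chelated zinc enediolate that adds to 6 through a closed bimetallic transition state, and the C2 oxygen of the resulting syn-aldol 7 then displaces an ortho fluorine of the aroyl ring by addition–elimination; the closest known reaction types are the direct zinc–ProPhenol syn-aldol of α-hydroxy aryl ketones and the SNAr closure of ortho-fluoroaryl ketones to chromanones, which have not been joined in one operation. Ring C closes in the 6-exo-trig mode by attack of O1 on C8a, a carbon activated by the ortho carbonyl and by two meta fluorines; the two ortho fluorines are equivalent, so no regiochemical choice arises. C3 and C2 are both set by the chiral dinuclear pocket (syn from the Z-enediolate, absolute sense from the ligand), and since O1 is the former aldehyde oxygen the syn-aldol translates without inversion into the 2,3-cis (2R,3S) ketol 8. The step needs syn over anti addition, one aldehyde face, closure through O–C2 and not O–C3, and no retro-aldol or C3 epimerisation: the C3 hydroxyl is tied to the C4 carbonyl by chelation or hydrogen bonding and could only close a strained five-membered ring, the SNAr is irreversible, and NaBH4 added to the same flask removes the enolisable C4 ketone before work-up.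

**Step 3**
Reactants: 9 (2R,3R)-2-[3,4-bis(benzyloxy)phenyl]-5,7-difluorochromane-3,4-diol
Product: 10 (2R,3R)-5,7-bis(benzyloxy)-2-[3,4-bis(benzyloxy)phenyl]chromane-3,4-diol (C4 epimers)
Conditions: BnOH, NaH, NMP, 90 °C
Reagents that add atoms: benzyl alcohol, OCc1ccccc1
Why: Twofold SNAr by sodium benzyloxide should replace both fluorines, because every donor oxygen is meta to each reacting carbon and the Meisenheimer charge therefore avoids the donor-bearing positions, while the diol, having no carbonyl left, is inert to base.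

**Step 4**
Reactants: 10 (2R,3R)-5,7-bis(benzyloxy)-2-[3,4-bis(benzyloxy)phenyl]chromane-3,4-diol
Product: 11 (2R,3R)-5,7-bis(benzyloxy)-2-[3,4-bis(benzyloxy)phenyl]-8-bromochromane-3,4-diol (C4 epimers)
Conditions: NBS, CH2Cl2, −78 → −20 °C
Reagents that add atoms: N-bromosuccinimide, O=C1CCC(=O)N1Br
Why: Electrophilic aromatic bromination of the phloroglucinol-type ring A goes to C8, the usual site in benzylated flavan-3-ols, so that C6 remains the only free nucleophilic position.

**Step 5**
Reactants: 11 (2R,3R)-5,7-bis(benzyloxy)-2-[3,4-bis(benzyloxy)phenyl]-8-bromochromane-3,4-diol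
Product: 12 8-bromo-5,7,3',4'-tetra-O-benzyl-(−)-epicatechin
Conditions: Et3SiH, CF3CO2H, CH2Cl2, −20 °C
Reagents that add atoms: none
Why: Ionic hydrogenation: the C4 hydroxyl ionises to a benzylic cation stabilised by O1 and the 5- and 7-benzyloxy groups and is reduced by the silane, the C8 bromine suppressing Friedel–Crafts self-condensation and C2 and C3 staying untouched.

**Step 6**
Reactants: 13 (−)-epicatechin
Product: 14 5,7,3',4'-tetra-O-benzyl-(−)-epicatechin
Conditions: BnBr, K2CO3, DMF, 0 °C → rt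
Reagents that add atoms: benzyl bromide, BrCc1ccccc1
Why: Williamson etherification of the four phenols, the secondary C3 alcohol not being deprotonated by carbonate.

**Step 7**
Reactants: 14 5,7,3',4'-tetra-O-benzyl-(−)-epicatechin
Product: 15 4β-(2-ethoxyethoxy)-5,7,3',4'-tetra-O-benzyl-(−)-epicatechin
Conditions: DDQ, 2-ethoxyethanol, CH2Cl2, rt
Reagents that add atoms: 2-ethoxyethanol, CCOCCO
Why: Benzylic oxidation by hydride abstraction at C4 (DDQ) gives a quinone-methide-type cation that the alcohol traps anti to the C3 hydroxyl, setting the 3,4-trans (4β) ether.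

**Step 8**
Reactants: 15 4β-(2-ethoxyethoxy)-5,7,3',4'-tetra-O-benzyl-(−)-epicatechin (two molecules)
Product: 16 5,7,3',4'-tetra-O-benzyl-epicatechin-(4β→8)-[4β-(2-ethoxyethoxy)-5,7,3',4'-tetra-O-benzyl-epicatechin]
Conditions: Zn(OSO2CF3)2, CH2Cl2, rt, stopped at partial conversion
Reagents that add atoms: none
Why: Lewis-acid-mediated Friedel–Crafts self-condensation in which one molecule ionises at C4 and is attacked by the free C8 of a second molecule anti to the C3 hydroxyl, setting the 4β→8 bond, the more hindered dimer reacting on more slowly and keeping its own 4-ether.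

**Step 9**
Reactants: 16 dimeric C4 electrophile
Product: 17 8-bromo-5,7,3',4'-tetra-O-benzyl-epicatechin-(4β→8)-[4β-(2-ethoxyethoxy)-5,7,3',4'-tetra-O-benzyl-epicatechin]
Conditions: NBS (1 equiv), CH2Cl2, −78 → −40 °C
Reagents that add atoms: N-bromosuccinimide, O=C1CCC(=O)N1Br
Why: Electrophilic aromatic bromination at the only free C8 (upper unit), the most reactive ring-A position, caps the electrophile against self-condensation in the next step.

**Step 10**
Reactants: 17 bromine-capped dimeric electrophile; 12 8-bromo-5,7,3',4'-tetra-O-benzyl-(−)-epicatechin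
Product: 18 8-bromo-5,7,3',4'-tetra-O-benzyl-epicatechin-(4β→8)-5,7,3',4'-tetra-O-benzyl-epicatechin-(4β→6)-8-bromo-5,7,3',4'-tetra-O-benzyl-epicatechin
Conditions: Me3SiOSO2CF3 (cat.), 4 Å molecular sieves, CH2Cl2, −78 → −30 °C, 12 in excess
Reagents that add atoms: none
Why: Friedel–Crafts flavanylation in which the ionised C4 of 17 is captured by C6 of 12 (C8 being blocked by bromine, the halo-capping tactic) from the face anti to the C3 hydroxyl, setting the 4β→6 bond.

**Step 11**
Reactants: 18 protected dibromo trimer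
Product: 19 epicatechin-(4β→8)-epicatechin-(4β→6)-epicatechin (CNP0178679.3)
Conditions: H2 (1 atm), Pd(OH)2 on carbon, Et3N, THF/MeOH/H2O, rt
Reagents that add atoms: none
Why: Hydrogenolysis should remove the twelve benzyl ethers and both aryl bromides, triethylamine taking up HBr so that the acid-labile interflavan bonds survive.

**Compound list**

1 | 1,3,5-trifluorobenzene | Fc1cc(F)cc(F)c1 | starting material
2 | 2-[(tert-butyldimethylsilyl)oxy]-N-methoxy-N-methylacetamide | CON(C)C(=O)CO[Si](C)(C)C(C)(C)C | starting material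
3 | 2,4,6-trifluorophenyllithium | [Li]c1c(F)cc(F)cc1F | intermediate
4 | 2-[(tert-butyldimethylsilyl)oxy]-1-(2,4,6-trifluorophenyl)ethan-1-one | CC(C)(C)[Si](C)(C)OCC(=O)c1c(F)cc(F)cc1F | intermediate
5 | 2-hydroxy-1-(2,4,6-trifluorophenyl)ethan-1-one | OCC(=O)c1c(F)cc(F)cc1F | intermediate
6 | 3,4-bis(benzyloxy)benzaldehyde | O=Cc1ccc(OCc2ccccc2)c(OCc2ccccc2)c1 | starting material
7 | (2S,3R)-3-[3,4-bis(benzyloxy)phenyl]-2,3-dihydroxy-1-(2,4,6-trifluorophenyl)propan-1-one (syn-aldol adduct) | O[C@H](c1ccc(OCc2ccccc2)c(OCc2ccccc2)c1)[C@H](O)C(=O)c1c(F)cc(F)cc1F | intermediate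
8 | (2R,3S)-2-[3,4-bis(benzyloxy)phenyl]-5,7-difluoro-3-hydroxychroman-4-one (2,3-cis) | Fc1cc(F)c2c(c1)O[C@H](c1ccc(OCc3ccccc3)c(OCc3ccccc3)c1)[C@H](O)C2=O | intermediate
9 | (2R,3R)-2-[3,4-bis(benzyloxy)phenyl]-5,7-difluorochromane-3,4-diol (2,3-cis, C4 epimers) | Fc1cc(F)c2c(c1)O[C@H](c1ccc(OCc3ccccc3)c(OCc3ccccc3)c1)[C@H](O)C2O | intermediate
10 | (2R,3R)-5,7-bis(benzyloxy)-2-[3,4-bis(benzyloxy)phenyl]chromane-3,4-diol (C4 epimers) | C(c1ccccc1)Oc1cc(OCc3ccccc3)c2c(c1)O[C@H](c1ccc(OCc3ccccc3)c(OCc3ccccc3)c1)[C@H](O)C2O | intermediate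
11 | (2R,3R)-5,7-bis(benzyloxy)-2-[3,4-bis(benzyloxy)phenyl]-8-bromochromane-3,4-diol (C4 epimers) | C(c1ccccc1)Oc1cc(OCc3ccccc3)c2c(c1Br)O[C@H](c1ccc(OCc3ccccc3)c(OCc3ccccc3)c1)[C@H](O)C2O | intermediate
12 | 8-bromo-5,7,3',4'-tetra-O-benzyl-(−)-epicatechin, (2R,3R) | C(c1ccccc1)Oc1cc(OCc3ccccc3)c2c(c1Br)O[C@H](c1ccc(OCc3ccccc3)c(OCc3ccccc3)c1)[C@H](O)C2 | intermediate
13 | (−)-epicatechin, (2R,3R) | Oc1cc(O)c2c(c1)O[C@H](c1ccc(O)c(O)c1)[C@H](O)C2 | starting material
14 | 5,7,3',4'-tetra-O-benzyl-(−)-epicatechin | C(c1ccccc1)Oc1cc(OCc3ccccc3)c2c(c1)O[C@H](c1ccc(OCc3ccccc3)c(OCc3ccccc3)c1)[C@H](O)C2 | intermediate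
15 | 4β-(2-ethoxyethoxy)-5,7,3',4'-tetra-O-benzyl-(−)-epicatechin (2,3-cis-3,4-trans) | C(c1ccccc1)Oc1cc(OCc3ccccc3)c2c(c1)O[C@H](c1ccc(OCc3ccccc3)c(OCc3ccccc3)c1)[C@H](O)[C@H]2OCCOCC | intermediate
16 | 5,7,3',4'-tetra-O-benzyl-epicatechin-(4β→8)-[4β-(2-ethoxyethoxy)-5,7,3',4'-tetra-O-benzyl-epicatechin] | C(c1ccccc1)Oc1cc(OCc3ccccc3)c2c(c1)O[C@H](c1ccc(OCc3ccccc3)c(OCc3ccccc3)c1)[C@H](O)[C@H]2c1c(OCc3ccccc3)cc(OCc3ccccc3)c2c1O[C@H](c1ccc(OCc3ccccc3)c(OCc3ccccc3)c1)[C@H](O)[C@H]2OCCOCC | intermediate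
17 | 8-bromo-5,7,3',4'-tetra-O-benzyl-epicatechin-(4β→8)-[4β-(2-ethoxyethoxy)-5,7,3',4'-tetra-O-benzyl-epicatechin] | C(c1ccccc1)Oc1cc(OCc3ccccc3)c2c(c1Br)O[C@H](c1ccc(OCc3ccccc3)c(OCc3ccccc3)c1)[C@H](O)[C@H]2c1c(OCc3ccccc3)cc(OCc3ccccc3)c2c1O[C@H](c1ccc(OCc3ccccc3)c(OCc3ccccc3)c1)[C@H](O)[C@H]2OCCOCC | intermediate
18 | 8-bromo-5,7,3',4'-tetra-O-benzyl-epicatechin-(4β→8)-5,7,3',4'-tetra-O-benzyl-epicatechin-(4β→6)-8-bromo-5,7,3',4'-tetra-O-benzyl-epicatechin | C(c1ccccc1)Oc1cc(OCc3ccccc3)c2c(c1Br)O[C@H](c1ccc(OCc3ccccc3)c(OCc3ccccc3)c1)[C@H](O)[C@H]2c1c(OCc3ccccc3)cc(OCc3ccccc3)c2c1O[C@H](c1ccc(OCc3ccccc3)c(OCc3ccccc3)c1)[C@H](O)[C@H]2c1c(OCc3ccccc3)c(Br)c2c(c1OCc3ccccc3)C[C@@H](O)[C@@H](c1ccc(OCc3ccccc3)c(OCc3ccccc3)c1)O2 | intermediate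
19 | epicatechin-(4β→8)-epicatechin-(4β→6)-epicatechin (CNP0178679.3) | Oc1cc(O)c2c(c1)O[C@H](c1ccc(O)c(O)c1)[C@H](O)[C@H]2c1c(O)cc(O)c2c1O[C@H](c1ccc(O)c(O)c1)[C@H](O)[C@H]2c1c(O)cc2c(c1O)C[C@@H](O)[C@@H](c1ccc(O)c(O)c1)O2 | target

**Count.** Total steps: 11. Longest linear sequence: 7 (steps 1–5, 10, 11); the other branch is steps 6–9, 10, 11.

**Steps most likely to fail**

1. Step 2. The aldol with the electron-rich aldehyde may be slow and reversible, eroding syn- and enantioselectivity. The C3 oxygen may compete for the C–F carbon in a five-membered closure. The ketol may epimerise at C3 before reduction. The fallback is stepwise, uses an O-protected donor and known reaction types, sets out from 4 (isolated when the acidic methanolysis of step 1 is left out) and 6, and returns at 9. A diisopinocampheylboron-enolate syn-aldol (Ipc2BOSO2CF3 of the appropriate hand, i-Pr2NEt, CH2Cl2, −78 °C, oxidative work-up) should give the silyl-protected syn-aldol F1, whose only free hydroxyl is at C2. K2CO3 in DMF at 0 °C should then close ring C by SNAr to the 3-silyloxy flavanone F2. NaBH4 in MeOH should give the silyl-protected diol F3, and Bu4NF in THF should release 9.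

2. Step 10. Capture at the hindered C6 of 12 may be slow, so that the C4 cation is consumed by self-condensation through C6 positions of 17 or the existing interflavan bond scrambles under acid. The fallback builds the chain from the bottom, sets out from 15 and 12, and returns at 18. Slow addition of 15 to an excess of 12 (Me3SiOSO2CF3, CH2Cl2, −78 °C) should give the 4β→6 dimer F4, whose only reactive site is C8 of its upper unit. Bromination of 15 with NBS should give the capped monomeric electrophile F5, and Lewis-acid coupling of F5 with F4 (chain extension at that C8) should give 18.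

3. Step 3. The second fluorine may resist substitution once the ring has become electron-rich, and the forcing basic conditions may degrade the diol. The fallback moves the exchange to the ketone oxidation level, where both fluorines are ortho or para to the C4 carbonyl. It sets out from 8 (isolated when the borohydride quench of step 2 is left out) and returns at 10. BnOH and K2CO3 in DMF at 0 °C → rt should give the 5,7-bis(benzyloxy) ketol F6, and NaBH4 in MeOH should give 10.

**Further compounds**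

F1 | step 2 | (2S,3R)-3-[3,4-bis(benzyloxy)phenyl]-2-[(tert-butyldimethylsilyl)oxy]-3-hydroxy-1-(2,4,6-trifluorophenyl)propan-1-one | O[C@H](c1ccc(OCc2ccccc2)c(OCc2ccccc2)c1)[C@H](O[Si](C)(C)C(C)(C)C)C(=O)c1c(F)cc(F)cc1F
F2 | step 2 | (2R,3S)-2-[3,4-bis(benzyloxy)phenyl]-3-[(tert-butyldimethylsilyl)oxy]-5,7-difluorochroman-4-one | Fc1cc(F)c2c(c1)O[C@H](c1ccc(OCc3ccccc3)c(OCc3ccccc3)c1)[C@H](O[Si](C)(C)C(C)(C)C)C2=O
F3 | step 2 | (2R,3R)-2-[3,4-bis(benzyloxy)phenyl]-3-[(tert-butyldimethylsilyl)oxy]-5,7-difluorochroman-4-ol (C4 epimers) | Fc1cc(F)c2c(c1)O[C@H](c1ccc(OCc3ccccc3)c(OCc3ccccc3)c1)[C@H](O[Si](C)(C)C(C)(C)C)C2O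
F4 | step 10 | 5,7,3',4'-tetra-O-benzyl-epicatechin-(4β→6)-8-bromo-5,7,3',4'-tetra-O-benzyl-epicatechin | C(c1ccccc1)Oc1cc(OCc3ccccc3)c2c(c1)O[C@H](c1ccc(OCc3ccccc3)c(OCc3ccccc3)c1)[C@H](O)[C@H]2c1c(OCc3ccccc3)c(Br)c2c(c1OCc3ccccc3)C[C@@H](O)[C@@H](c1ccc(OCc3ccccc3)c(OCc3ccccc3)c1)O2
F5 | step 10 | 8-bromo-4β-(2-ethoxyethoxy)-5,7,3',4'-tetra-O-benzyl-(−)-epicatechin | C(c1ccccc1)Oc1cc(OCc3ccccc3)c2c(c1Br)O[C@H](c1ccc(OCc3ccccc3)c(OCc3ccccc3)c1)[C@H](O)[C@H]2OCCOCC
F6 | step 3 | (2R,3S)-5,7-bis(benzyloxy)-2-[3,4-bis(benzyloxy)phenyl]-3-hydroxychroman-4-one | C(c1ccccc1)Oc1cc(OCc3ccccc3)c2c(c1)O[C@H](c1ccc(OCc3ccccc3)c(OCc3ccccc3)c1)[C@H](O)C2=O
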